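**Strategy**

Ring B of the 1-aryl-1,2-dihydronaphthalene is disconnected at C1–C2 and at the C3=C4 styrene bond. The key step exploits the para-hydroxyl of the pendant guaiacyl ring, which makes the diaryl methine C1 a latent p-quinone methide carbon, and the formyl group on C2, which makes C2 an enamine carbon. In one operation the enamine of succinaldehyde adds 1,6 to the quinone methide (C1–C2) and its second aldehyde arm condenses with the formyl group of ring A (C3=C4), setting both stereocentres. The precursor is a racemic 3-aryl-1,3-dihydroisobenzofuran-1-ol, a lactol that masks the formyl group and the quinone methide alike. Chemoselective reduction of the conjugated aldehyde completes the route.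

Key step: step 4

Remark: 3 and 9 (commercial aqueous solution, extracted into CHCl3 before use) are taken as purchased materials; locants C1 to C8a are those of the dihydronaphthalene ring system of the target.

**Route**

Step 1
Reactants: 1 2-bromo-4-hydroxy-5-methoxybenzaldehyde (6-bromovanillin)
Product: 2 2-bromo-4-(tert-butyldimethylsilyloxy)-5-methoxybenzaldehyde
Conditions: TBSCl, imidazole, DMF, rt
Reagents that add atoms: tert-butyldimethylsilyl chloride (TBSCl), CC(C)(C)[Si](C)(C)Cl
Why: Imidazole-promoted O-silylation of the phenol (silyl ether formation) should be clean because the phenol is the only nucleophilic site, and the aryl silyl ether tolerates the organolithium chemistry of step 2.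

Step 2
Reactants: 2 2-bromo-4-(tert-butyldimethylsilyloxy)-5-methoxybenzaldehyde; 3 4-(tert-butyldimethylsilyloxy)-3-methoxybenzaldehyde
Product: 7 5-(tert-butyldimethylsilyloxy)-3-[4-(tert-butyldimethylsilyloxy)-3-methoxyphenyl]-6-methoxy-1,3-dihydroisobenzofuran-1-ol (racemic lactol; both C1 epimers), via lithium amino alkoxide 4 (not isolated), via aryllithium 5 (not isolated), via dilithium alkoxide 6 (not isolated)
Conditions: Me2NCH2CH2NHMe, n-BuLi, THF, −20 °C; then 2; n-BuLi, −78 °C; then 3, −78 to 0 °C; aq NH4Cl
Reagents that add atoms: none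
Why: Addition of LiN(Me)CH2CH2NMe2 to the formyl group protects it in situ as lithium α-amino alkoxide 4, bromine–lithium exchange gives aryllithium 5, its 1,2-addition to aldehyde 3 gives 6, and on aqueous work-up the amino alkoxide collapses to the aldehyde, which the new benzylic hydroxyl traps as the five-membered lactol; the carbinol stereocentre is formed racemic and is erased in step 4.

Step 3
Reactants: 7 5-(tert-butyldimethylsilyloxy)-3-[4-(tert-butyldimethylsilyloxy)-3-methoxyphenyl]-6-methoxy-1,3-dihydroisobenzofuran-1-ol
Product: 8 3-(4-hydroxy-3-methoxyphenyl)-6-methoxy-1,3-dihydroisobenzofuran-1,5-diol (racemic lactol; both C1 epimers)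
Conditions: Bu4NF, AcOH, THF, 0 °C
Reagents that add atoms: none
Why: Fluoride-mediated desilylation of both aryl silyl ethers is driven by the Si–F bond strength, and the acetic acid buffer keeps the liberated phenols protonated so that no quinone methide is released prematurely from the p-hydroxybenzylic ether.

Step 4
Reactants: 8 3-(4-hydroxy-3-methoxyphenyl)-6-methoxy-1,3-dihydroisobenzofuran-1,5-diol; 9 succinaldehyde (butanedial)
Product: 13 (1S,2R)-7-hydroxy-1-(4-hydroxy-3-methoxyphenyl)-6-methoxy-1,2-dihydronaphthalene-2,3-dicarbaldehyde, via ortho-formyl p-quinone methide 10 (not isolated), via acyclic trialdehyde adduct 11 (not isolated), via aldol adduct 12 (not isolated)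
Conditions: 9 (3 equiv), (R)-α,α-diphenylprolinol trimethylsilyl ether (20 mol %), 4-nitrobenzoic acid (20 mol %), CHCl3, 0 °C to rt
Reagents that add atoms: none
Why: The acid co-catalyst opens lactol 8 by a retro-oxa-1,6-addition, driven by the para-hydroxyl of the guaiacyl ring, to the ortho-formyl p-quinone methide 10; the (E)-enamine formed from succinaldehyde and the catalyst adds to its exocyclic methide carbon (C1–C2) with rearomatisation to give 11, a second enamine on the unbranched aldehyde arm attacks the ring A formyl carbon, and aldol 12 loses water to the conjugated enal (C3=C4). The closest known reaction types are the enamine-catalysed 1,6-addition of aldehydes to p-quinone methides and the amine-catalysed domino Michael/aldol condensation in which succinaldehyde serves as the four-carbon partner. Ring B closes in the aldol step by a 6-(enolexo)-exo-trig addition that the following E1cB dehydration makes irreversible. C2 is controlled by the catalyst, whose diphenyl(trimethylsilyloxy)methyl group shields one enamine face so that the (R)-catalyst should deliver the 2R configuration; C1 is controlled by the relative topicity of the addition, where the synclinal open transition state familiar from enamine additions to nitroalkenes places the quinoid ring over the enamine nitrogen and should lead to 1S, that is to the 1,2-trans product, which is also expected to be the more stable diastereomer. The step needs the enamine to engage the quinone methide before the aryl aldehyde and needs C2 to keep its configuration: the first is secured by the far higher electrophilicity of the quinone methide compared with the formyl group, which is deactivated by the para-hydroxyl of ring A, the second by the α-branching of the C2 aldehyde in 11 and 13, which the bulky secondary amine should not convert into an enamine.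

Step 5
Reactants: 13 (1S,2R)-7-hydroxy-1-(4-hydroxy-3-methoxyphenyl)-6-methoxy-1,2-dihydronaphthalene-2,3-dicarbaldehyde
Product: 14 (1S,2R)-7-hydroxy-1-(4-hydroxy-3-methoxyphenyl)-3-(hydroxymethyl)-6-methoxy-1,2-dihydronaphthalene-2-carbaldehyde (target)
Conditions: NaBH4, CeCl3·7H2O, EtOH/H2O, −15 °C
Reagents that add atoms: none
Why: Luche reduction: in aqueous ethanol CeCl3 converts the saturated, more electrophilic C2 aldehyde reversibly into its hydrate or hemiacetal, which borohydride does not attack, so the conjugated aldehyde should be reduced selectively in the 1,2-sense to the allylic alcohol while the C2 aldehyde is released again on work-up and neither stereocentre is touched.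

**Compound list**

1 | 2-bromo-4-hydroxy-5-methoxybenzaldehyde (6-bromovanillin) | COc1cc(C=O)c(Br)cc1O | starting material
2 | 2-bromo-4-(tert-butyldimethylsilyloxy)-5-methoxybenzaldehyde | COc1cc(C=O)c(Br)cc1O[Si](C)(C)C(C)(C)C | intermediate
3 | 4-(tert-butyldimethylsilyloxy)-3-methoxybenzaldehyde | COc1cc(C=O)ccc1O[Si](C)(C)C(C)(C)C | starting material
4 | lithium [2-bromo-4-(tert-butyldimethylsilyloxy)-5-methoxyphenyl]{[2-(dimethylamino)ethyl](methyl)amino}methanolate | COc1cc(C(O[Li])N(C)CCN(C)C)c(Br)cc1O[Si](C)(C)C(C)(C)C | intermediate (not isolated)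
5 | aryllithium formed from 4 by bromine–lithium exchange | COc1cc(C(O[Li])N(C)CCN(C)C)c([Li])cc1O[Si](C)(C)C(C)(C)C | intermediate (not isolated)
6 | dilithium alkoxide from addition of 5 to 3 | COc1cc(C(O[Li])N(C)CCN(C)C)c(C(O[Li])c2ccc(O[Si](C)(C)C(C)(C)C)c(OC)c2)cc1O[Si](C)(C)C(C)(C)C | intermediate (not isolated)
7 | 5-(tert-butyldimethylsilyloxy)-3-[4-(tert-butyldimethylsilyloxy)-3-methoxyphenyl]-6-methoxy-1,3-dihydroisobenzofuran-1-ol (racemic, both C1 epimers) | COc1cc2C(O)OC(c3ccc(O[Si](C)(C)C(C)(C)C)c(OC)c3)c2cc1O[Si](C)(C)C(C)(C)C | intermediate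
8 | 3-(4-hydroxy-3-methoxyphenyl)-6-methoxy-1,3-dihydroisobenzofuran-1,5-diol (racemic, both C1 epimers) | COc1cc2C(O)OC(c3ccc(O)c(OC)c3)c2cc1O | intermediate
9 | succinaldehyde (butanedial) | O=CCCC=O | starting material
10 | 4-hydroxy-5-methoxy-2-[(3-methoxy-4-oxocyclohexa-2,5-dien-1-ylidene)methyl]benzaldehyde (either alkene geometry) | COc1cc(C=O)c(C=C2C=CC(=O)C(OC)=C2)cc1O | intermediate (not isolated)
11 | (2S)-2-[(S)-(2-formyl-5-hydroxy-4-methoxyphenyl)(4-hydroxy-3-methoxyphenyl)methyl]butanedial | COc1cc([C@@H](c2cc(O)c(OC)cc2C=O)[C@H](CC=O)C=O)ccc1O | intermediate (not isolated)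
12 | (1S,2R)-4,7-dihydroxy-1-(4-hydroxy-3-methoxyphenyl)-6-methoxy-1,2,3,4-tetrahydronaphthalene-2,3-dicarbaldehyde (configuration at C3 and C4 not defined) | COc1cc([C@H]2c3cc(O)c(OC)cc3C(O)C(C=O)[C@@H]2C=O)ccc1O | intermediate (not isolated)
13 | (1S,2R)-7-hydroxy-1-(4-hydroxy-3-methoxyphenyl)-6-methoxy-1,2-dihydronaphthalene-2,3-dicarbaldehyde | COc1cc([C@H]2c3cc(O)c(OC)cc3C=C(C=O)[C@@H]2C=O)ccc1O | intermediate
14 | (1S,2R)-7-hydroxy-1-(4-hydroxy-3-methoxyphenyl)-3-(hydroxymethyl)-6-methoxy-1,2-dihydronaphthalene-2-carbaldehyde | COc1cc([C@H]2c3cc(O)c(OC)cc3C=C(CO)[C@@H]2C=O)ccc1O | target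

**Step count and risks**

Total step count: 5. Longest linear sequence: 5 steps (1 → 2 → 7 → 8 → 13 → 14).

Steps most likely to fail:

1. Step 4. The process at risk is poor facial selectivity at the quinone methide carbon in the intermolecular addition, which would divert material into the 1,2-cis diastereomer. It is aggravated by self-condensation of succinaldehyde and by dehydration of the lactol toward an isobenzofuran instead of ring opening. The fallback sets out from 7 and comes back at 13; it inverts the order of the two bond formations so that C1–C2 is closed intramolecularly. Lactol 7 reacts through its hydroxy aldehyde tautomer and cannot release a quinone methide while its phenols are silylated. An amine-catalysed cross-aldol condensation with 4,4-dimethoxybutanal (pyrrolidine, 4-(dimethylamino)benzoic acid, CH2Cl2) should give (E)-3-{4-(tert-butyldimethylsilyloxy)-2-[[4-(tert-butyldimethylsilyloxy)-3-methoxyphenyl](hydroxy)methyl]-5-methoxyphenyl}-2-(2,2-dimethoxyethyl)prop-2-enal F1, written in its open-chain form. Bu4NF/AcOH should then give the bis-phenol (E)-2-(2,2-dimethoxyethyl)-3-{4-hydroxy-2-[hydroxy(4-hydroxy-3-methoxyphenyl)methyl]-5-methoxyphenyl}prop-2-enal F2. In wet CHCl3, CF3CO2H should hydrolyse the dimethyl acetal and ionise the benzylic hydroxyl to the quinone methide. The (R)-configured catalyst of step 4 should then close ring B by a 6-exo-trig intramolecular enamine 1,6-addition, whose cyclic transition state ties the configuration of C1 to the catalyst-controlled C2, to give 13.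

2. Step 5. The process at risk is loss of chemoselectivity: hydride delivery to the saturated C2 aldehyde if its masking as hydrate or hemiacetal is incomplete, or if deprotonation of the ring A phenol deactivates the conjugated aldehyde. The fallback sets out from 13 and comes back at 14; it makes the masking a discrete operation. Selective acetalisation of the saturated aldehyde (HC(OMe)3, MeOH, catalytic CeCl3·7H2O, conditions that leave conjugated aldehydes untouched) should give (1S,2R)-2-(dimethoxymethyl)-7-hydroxy-1-(4-hydroxy-3-methoxyphenyl)-6-methoxy-1,2-dihydronaphthalene-3-carbaldehyde F3. NaBH4 in MeOH at 0 °C should reduce the remaining conjugated aldehyde to (1S,2R)-2-(dimethoxymethyl)-3-(hydroxymethyl)-1-(4-hydroxy-3-methoxyphenyl)-6-methoxy-1,2-dihydronaphthalen-7-ol F4. Mild hydrolysis (pyridinium p-toluenesulfonate, acetone/H2O) should release 14.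

3. Step 2. The process at risk is incomplete bromine–lithium exchange or premature collapse of the lithium amino alkoxide, followed by butyl addition to the liberated formyl group. The fallback sets out from 2 and comes back at 7; it protects the formyl group as an isolated acetal. Treatment of 2 with 1,2-bis(trimethylsilyloxy)ethane and catalytic Me3SiOTf (CH2Cl2, −78 °C) should give 2-[2-bromo-4-(tert-butyldimethylsilyloxy)-5-methoxyphenyl]-1,3-dioxolane F5. Bromine–lithium exchange (n-BuLi, THF, −78 °C) and addition to 3 should give [4-(tert-butyldimethylsilyloxy)-3-methoxyphenyl][5-(tert-butyldimethylsilyloxy)-2-(1,3-dioxolan-2-yl)-4-methoxyphenyl]methanol F6 (racemic). Hydrolysis with pyridinium p-toluenesulfonate in wet acetone should release the aldehyde, which closes to lactol 7.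

Further compounds
F1 | step 4 | (E)-3-{4-(tert-butyldimethylsilyloxy)-2-[[4-(tert-butyldimethylsilyloxy)-3-methoxyphenyl](hydroxy)methyl]-5-methoxyphenyl}-2-(2,2-dimethoxyethyl)prop-2-enal | COC(OC)C/C(C=O)=C\c1cc(OC)c(O[Si](C)(C)C(C)(C)C)cc1C(O)c1ccc(O[Si](C)(C)C(C)(C)C)c(OC)c1
F2 | step 4 | (E)-2-(2,2-dimethoxyethyl)-3-{4-hydroxy-2-[hydroxy(4-hydroxy-3-methoxyphenyl)methyl]-5-methoxyphenyl}prop-2-enal | COC(OC)C/C(C=O)=C\c1cc(OC)c(O)cc1C(O)c1ccc(O)c(OC)c1
F3 | step 5 | (1S,2R)-2-(dimethoxymethyl)-7-hydroxy-1-(4-hydroxy-3-methoxyphenyl)-6-methoxy-1,2-dihydronaphthalene-3-carbaldehyde | COc1cc([C@H]2c3cc(O)c(OC)cc3C=C(C=O)[C@@H]2C(OC)OC)ccc1O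
F4 | step 5 | (1S,2R)-2-(dimethoxymethyl)-3-(hydroxymethyl)-1-(4-hydroxy-3-methoxyphenyl)-6-methoxy-1,2-dihydronaphthalen-7-ol | COc1cc([C@H]2c3cc(O)c(OC)cc3C=C(CO)[C@@H]2C(OC)OC)ccc1O
F5 | step 2 | 2-[2-bromo-4-(tert-butyldimethylsilyloxy)-5-methoxyphenyl]-1,3-dioxolane | COc1cc(C2OCCO2)c(Br)cc1O[Si](C)(C)C(C)(C)C
F6 | step 2 | [4-(tert-butyldimethylsilyloxy)-3-methoxyphenyl][5-(tert-butyldimethylsilyloxy)-2-(1,3-dioxolan-2-yl)-4-methoxyphenyl]methanol | COc1cc(C2OCCO2)c(C(O)c2ccc(O[Si](C)(C)C(C)(C)C)c(OC)c2)cc1O[Si](C)(C)C(C)(C)C
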